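Two questions stand for this flask: how it stands at the asked time, and how much complex with two exchanged it holds.

| setting | ash | maple | flask |
|---|---|---|---|
| starting complex | 0.14 M | 0.14 M | 0.14 M |
| incoming ligand | 2.5 equiv | 2.5 equiv | 2.50 equiv |
| leaving ligand | 5 equiv | 7.5 equiv | 5.00 equiv |
| remark | the very flask that is asked about, followed so far | run made earlier |  |
| time |  |  | 1.5 h |

| run | time / min | complex with two exchanged / % | complex with one exchanged / % |
|---|---|---|---|
| ash | 3.00 | 79 | 9 |
| ash | 10.0 | 95 | 0 |
| ash | 15.0 | 97 | 0 |
| ash | 25.0 | 99 | 0 |
| ash | 40.0 | 95 | 3 |
| maple | 3.00 | 84 | 12 |
| maple | 5.00 | 92 | 5 |
| maple | 10.0 | 96 | 0 |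
| maple | 20.0 | 95 | 0 |
| maple | 40.0 | 97 | 0 |

(readings scatter by 1.5 percentage points)

1. the state of affairs at 1.5 h: stopped, and by what, or still going (all of the starting complex has reacted / forward and back rates have come level / it is still moving / the incoming ligand has run out first)
2. the complex with two exchanged standing at 1.5 h, as a percentage of the starting complex charged

- the reaction counts as stopped when no species that holds the starting complex changes by six tenths of a point or more over the second half of the time

The reckoning here counts turnovers. The turnover budget B, the exchanges that the charge of incoming ligand can pay per starting complex, is 2.50. Each complex with two exchanged costs two exchanges, so B is larger than that by 0.500, and the starting complex is the limiting reagent.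

The ash readings form a ladder of times. At 3.00 min, the first rung, the ash flask already reads 79% complex with two exchanged and 9% complex with one exchanged. By 10.0 min, the complex with one exchanged reads 0% in the ash flask. From there to 40.0 min the ash readings of complex with two exchanged rise and fall without a steady drift, with a scatter of 1.5 percentage points, and average 96.5%. The asked 1.5 h is 9.00 times the first flat reading, so this reckoning commits to a flask stopped with its starting complex consumed, at about that average.

The forecast, parting from this reckoning on the stop, gives forward and back rates have come level at 96.5%, as a shortfall that “fits an equilibrium lying far to the product side”.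

The flask gives all of the starting complex has reacted, with 95.9% of complex with two exchanged.

    starting complex + incoming ligand → leaving ligand + complex with one exchanged (k = 0.110 M⁻¹ s⁻¹)
    complex with two exchanged + incoming ligand ⇌ leaving ligand + complex with three exchanged (K = 0.650, k = 0.00710 M⁻¹ s⁻¹)
    complex with one exchanged + incoming ligand → leaving ligand + complex with two exchanged (k = 0.130 M⁻¹ s⁻¹)

At 1.50 h the flask holds 0% starting complex, 4.07% complex with three exchanged and 18% of its incoming ligand, so about 2.04 of B is spent. The neighbouring flask, charged with 1.00 equiv of incoming ligand, has a budget of 1.00, which is less than the two exchanges that each complex with two exchanged costs. At 1.50 h that neighbour has 0% of its incoming ligand left and 33% of its starting complex, with 33.2% complex with one exchanged. Its complex with two exchanged stands at 33.4%.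

The numbers in the tables were generated by integration with made-up constants; the scatter is artificial.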